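**Plan**

Numbering: C1–C5 pentyl chain, C6 pentyl-bearing ring carbon, C7 ring carbinol, C8 ring CH2, C9 ring carbon carrying the side chain, C10 acyloxy carbinol, C11–C19 non-8-enyl chain, O1 ring oxygen.
Retrosynthetic cuts, in this order: the stearate C–O bond at C10; the C10–C11 bond (aldehyde plus Grignard reagent); O1–C6 and C5–C6 together, which opens the oxolane to an acyclic diazoketone; finally C6–C7 (acylation of diazomethane) and the O–pentenyl ether bond.
Enabling feature: C6 is the one carbon at which O1–C6 and C5–C6 meet, and it sits next to oxygenated C7, so with C7 as a ketone C6 can be a carbenoid carbon; the C9 ether oxygen lies 1,5 to it and closes the five-membered ring as an oxonium ylide, and the allylic group on that oxygen then moves onto C6.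
Forward order: (R)-malate supplies C7–C10; the pentenyl ether and the diazo carbon are attached; the oxolane (the only ring) is closed with C1–C5 in place; then C7 is reduced, the side-chain alkene saturated, C11–C19 joined at C10 and the stearate installed.
Stereochemistry: C9 from (R)-malate; C6 from C9 through the trans-selective ylide shift; C7 from C6 by hydride attack anti to the C6 chain; C10 from C9 by chelation-controlled Grignard addition.

Key step: step 7

Remark on the chemistry: racemic pent-1-en-3-ol is used, so every pent-1-en-3-yl ether intermediate is carried as a mixture of both configurations at the pentenyl carbon. Both converge in the key step, and the E/Z composition of the resulting pent-2-enyl alkene does not matter because it is hydrogenated.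

**Route**

Step 1
Reactants: 1 dimethyl (R)-malate
Product: 2 methyl (3R)-3,4-dihydroxybutanoate
Conditions: BH3·SMe2 (1.05 equiv), NaBH4 (5 mol%), THF, 0 °C to rt; then MeOH
Reagents that add atoms: none
Why: Chemoselective borane reduction of an α-hydroxy ester, in which BH3 first forms an alkoxyborane at the hydroxyl and, with catalytic NaBH4, hydride is delivered through a five-membered ring to the adjacent ester only, so the distal ester and the stereocentre that becomes C9 stay untouched.

Step 2
Reactants: 2 methyl (3R)-3,4-dihydroxybutanoate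
Product: 3 methyl (3R)-4-[(tert-butyldiphenylsilyl)oxy]-3-hydroxybutanoate
Conditions: TBDPSCl (1.05 equiv), imidazole, DMF, 0 °C
Reagents that add atoms: tert-butyl(chloro)diphenylsilane, CC(C)(C)[Si](Cl)(c1ccccc1)c1ccccc1
Why: Silyl ether formation is selective for the primary hydroxyl because the bulky silyl chloride reacts far faster at the unhindered CH2OH than at the secondary carbinol at 0 °C.

Step 3
Reactants: 4 pent-1-en-3-ol (racemic)
Product: 5 pent-1-en-3-yl 2,2,2-trichloroacetimidate (racemic)
Conditions: Cl3CCN (1.2 equiv), DBU (10 mol%), CH2Cl2, 0 °C; filtered through Et3N-deactivated silica and used at once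
Reagents that add atoms: trichloroacetonitrile, N#CC(Cl)(Cl)Cl
Why: Base-catalysed addition of an alcohol to trichloroacetonitrile (trichloroacetimidate formation) is general for secondary allylic alcohols, and at 0 °C the imidate should not undergo the thermal [3,3]-rearrangement to the allylic amide.

Step 4
Reactants: 3 methyl (3R)-4-[(tert-butyldiphenylsilyl)oxy]-3-hydroxybutanoate; 5 pent-1-en-3-yl 2,2,2-trichloroacetimidate
Product: 6 methyl (3R)-4-[(tert-butyldiphenylsilyl)oxy]-3-(pent-1-en-3-yloxy)butanoate (both configurations at the pentenyl carbon)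
Conditions: 5 (2.5 equiv), TfOH (5 mol%), cyclohexane/CH2Cl2 2:1, 0 °C
Reagents that add atoms: pent-1-en-3-yl 2,2,2-trichloroacetimidate (5), C=CC(CC)OC(=N)C(Cl)(Cl)Cl
Why: Brønsted acid-catalysed O-alkylation with a trichloroacetimidate, in which protonation at nitrogen releases neutral trichloroacetamide and the contact ion pair should collapse with the secondary hydroxyl at the more substituted allyl terminus in a non-polar medium, under non-basic conditions that cause neither β-elimination nor silyl migration; the new ether centre forms without control, which is acceptable because step 7 removes it.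

Step 5
Reactants: 6 methyl (3R)-4-[(tert-butyldiphenylsilyl)oxy]-3-(pent-1-en-3-yloxy)butanoate
Product: 7 (3R)-4-[(tert-butyldiphenylsilyl)oxy]-3-(pent-1-en-3-yloxy)butanoic acid
Conditions: LiOH·H2O (2 equiv), THF/MeOH/H2O, 0 °C to rt; then 1 M HCl to pH 3 at 0 °C
Reagents that add atoms: lithium hydroxide, [Li+].[OH-]
Why: Ester saponification with LiOH at or below room temperature should cleave the methyl ester while the tert-butyldiphenylsilyl ether and the β-alkoxy group, which would need stronger base or heat to be lost, stay in place.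

Step 6
Reactants: 7 (3R)-4-[(tert-butyldiphenylsilyl)oxy]-3-(pent-1-en-3-yloxy)butanoic acid
Product: 9 (4R)-5-[(tert-butyldiphenylsilyl)oxy]-1-diazo-4-(pent-1-en-3-yloxy)pentan-2-one, via isobutyl carbonic mixed anhydride 8 (not isolated)
Conditions: iBuOCOCl, Et3N, Et2O, 0 °C; filter; then CH2N2 (excess, Et2O), 0 °C to rt
Reagents that add atoms: diazomethane, C=[N+]=[N-]
Why: Acylation of diazomethane by a mixed carbonic anhydride (first stage of an Arndt–Eistert sequence), in which diazomethane attacks the more electrophilic acyl carbonyl and the departing carbonate removes the proton of the diazonium intermediate, so the α-diazoketone forms without free HCl.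

Step 7
Reactants: 9 (4R)-5-[(tert-butyldiphenylsilyl)oxy]-1-diazo-4-(pent-1-en-3-yloxy)pentan-2-one
Product: 12 (2S,5R)-5-{[(tert-butyldiphenylsilyl)oxy]methyl}-2-[(2E)-pent-2-en-1-yl]oxolan-3-one, via copper carbenoid 10 (not isolated), via oxonium ylide 11 (not isolated)
Conditions: Cu(acac)2 (5 mol%), THF, reflux; 9 added slowly by syringe pump to about 0.01 M
Reagents that add atoms: none
Why: Cu(acac)2 decomposes diazoketone 9 with loss of N2 to the electrophilic keto-carbenoid 10, a lone pair of the C9 ether oxygen adds to its carbenoid carbon C6 to give the cyclic oxonium ylide 11, and the pent-1-en-3-yl group then passes from oxygen to C6 in a suprafacial [2,3]-sigmatropic shift with allylic transposition, so that O1–C6 and C5–C6 form in one operation and the branched ether emerges as a linear pent-2-enyl chain. The closest known reaction type is the copper-catalysed tandem oxonium ylide formation and [2,3]-rearrangement of allyl ethers of 4-alkoxy-1-diazoalkan-2-ones, which gives trans-2,5-disubstituted oxolan-3-ones. The oxolane ring closes in a five-membered exo mode, the oxygen attacking a trigonal carbenoid carbon whose bond to copper lies outside the ring being formed. The new C6 stereocentre is controlled by C9: in 11 the allylic group on the oxonium oxygen sits trans to the neighbouring silyloxymethyl group and is delivered to C6 on that same face, which should give the 2,5-trans (2S,5R) ketone. The step needs ylide formation to win over C–H insertion, cyclopropanation and carbene dimerisation, [2,3]-shift to win over [1,2]-shift, and high trans selectivity; these should be secured by the 1,5 placement of a Lewis-basic ether oxygen, the moderate electrophilicity of a copper carbenoid, the non-nucleophilic silyl ether, slow addition at high dilution, and the bulk of the group next to the oxonium centre. Both epimers at the pentenyl carbon converge because that carbon becomes an alkene carbon, and the alkene geometry (E expected from a pseudo-equatorial ethyl group in the envelope transition state) is irrelevant after step 9.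

Step 8
Reactants: 12 (2S,5R)-5-{[(tert-butyldiphenylsilyl)oxy]methyl}-2-[(2E)-pent-2-en-1-yl]oxolan-3-one
Product: 13 (2S,3S,5R)-5-{[(tert-butyldiphenylsilyl)oxy]methyl}-2-[(2E)-pent-2-en-1-yl]oxolan-3-ol
Conditions: LiBH(sBu)3 (1.2 equiv), THF, −78 °C; then H2O
Reagents that add atoms: none
Why: Diastereoselective ketone reduction with a bulky trialkylborohydride, in which hydride adds to the C7 carbonyl from the face opposite the adjacent C6 chain, so the new hydroxyl is cis to that chain and C7 is set as S.

Step 9
Reactants: 13 (2S,3S,5R)-5-{[(tert-butyldiphenylsilyl)oxy]methyl}-2-[(2E)-pent-2-en-1-yl]oxolan-3-ol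
Product: 14 (2S,3S,5R)-5-{[(tert-butyldiphenylsilyl)oxy]methyl}-2-pentyloxolan-3-ol
Conditions: H2 (1 atm), 10% Pd/C, EtOAc, rt
Reagents that add atoms: none
Why: Heterogeneous catalytic hydrogenation saturates the disubstituted alkene, while the silyl ether, the free alcohol and the ring C–O bonds (none allylic or benzylic) are inert.

Step 10
Reactants: 14 (2S,3S,5R)-5-{[(tert-butyldiphenylsilyl)oxy]methyl}-2-pentyloxolan-3-ol
Product: 15 tert-butyl({(2R,4S,5S)-4-[(4-methoxybenzyl)oxy]-5-pentyloxolan-2-yl}methoxy)diphenylsilane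
Conditions: NaH (1.5 equiv), PMBCl (1.3 equiv), Bu4NI (10 mol%), THF/DMF, 0 °C to rt
Reagents that add atoms: 4-methoxybenzyl chloride, COc1ccc(CCl)cc1
Why: Williamson ether synthesis on the sodium alkoxide, accelerated by iodide exchange, installs a C7 protecting group that survives fluoride, oxidation, a Grignard reagent and acylation and can later be removed oxidatively without touching an alkene or an ester.

Step 11
Reactants: 15 tert-butyl({(2R,4S,5S)-4-[(4-methoxybenzyl)oxy]-5-pentyloxolan-2-yl}methoxy)diphenylsilane
Product: 16 {(2R,4S,5S)-4-[(4-methoxybenzyl)oxy]-5-pentyloxolan-2-yl}methanol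
Conditions: TBAF (1.2 equiv), THF, 0 °C to rt
Reagents that add atoms: none
Why: Fluoride-mediated desilylation, driven by Si–F bond formation, frees the primary C10 alcohol and leaves the benzylic ether alone.

Step 12
Reactants: 16 {(2R,4S,5S)-4-[(4-methoxybenzyl)oxy]-5-pentyloxolan-2-yl}methanol
Product: 17 (2R,4S,5S)-4-[(4-methoxybenzyl)oxy]-5-pentyloxolane-2-carbaldehyde
Conditions: Dess–Martin periodinane (1.3 equiv), CH2Cl2, 0 °C to rt; crude aldehyde dried azeotropically and used directly
Reagents that add atoms: none
Why: Dess–Martin oxidation takes the primary alcohol to the aldehyde under mild non-basic conditions, without over-oxidation and without epimerising the α-alkoxy C9 centre.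

Step 13
Reactants: 18 9-bromonon-1-ene
Product: 19 non-8-en-1-ylmagnesium bromide (titrated Et2O solution)
Conditions: Mg turnings, I2 (cat.), Et2O, reflux
Reagents that add atoms: magnesium, [Mg]
Why: Grignard reagent formation by insertion of magnesium into the primary C–Br bond, with the terminal alkene too remote to cyclise onto the organometallic centre.

Step 14
Reactants: 17 (2R,4S,5S)-4-[(4-methoxybenzyl)oxy]-5-pentyloxolane-2-carbaldehyde; 19 non-8-en-1-ylmagnesium bromide
Product: 20 (1R)-1-{(2R,4S,5S)-4-[(4-methoxybenzyl)oxy]-5-pentyloxolan-2-yl}dec-9-en-1-ol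
Conditions: MgBr2·OEt2 (2 equiv), CH2Cl2, −78 °C; then 19 (1.5 equiv, Et2O), −78 to −40 °C; then H2O
Reagents that add atoms: non-8-en-1-ylmagnesium bromide (19), C=CCCCCCCC[Mg]Br
Why: Chelation-controlled Grignard addition to an α-alkoxy aldehyde, in which magnesium bridges O1 and the aldehyde oxygen in a five-membered chelate and the nucleophile adds to the exposed face on the side of the C9 hydrogen, which should give the threo (9R,10R) alcohol.

Step 15
Reactants: 20 (1R)-1-{(2R,4S,5S)-4-[(4-methoxybenzyl)oxy]-5-pentyloxolan-2-yl}dec-9-en-1-ol; 21 stearoyl chloride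
Product: 22 (1R)-1-{(2R,4S,5S)-4-[(4-methoxybenzyl)oxy]-5-pentyloxolan-2-yl}dec-9-en-1-yl octadecanoate
Conditions: 21 (1.3 equiv), Et3N, DMAP (10 mol%), CH2Cl2, 0 °C to rt
Reagents that add atoms: stearoyl chloride (21), CCCCCCCCCCCCCCCCCC(=O)Cl
Why: DMAP-catalysed acylation through the N-acylpyridinium ion esterifies the only free hydroxyl, the one at C10.

Step 16
Reactants: 22 (1R)-1-{(2R,4S,5S)-4-[(4-methoxybenzyl)oxy]-5-pentyloxolan-2-yl}dec-9-en-1-yl octadecanoate
Product: 23 (1R)-1-[(2R,4S,5S)-4-hydroxy-5-pentyloxolan-2-yl]dec-9-en-1-yl octadecanoate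
Conditions: DDQ (1.3 equiv), CH2Cl2/pH 7 phosphate buffer 10:1, 0 °C to rt
Reagents that add atoms: none
Why: Oxidative cleavage of a 4-methoxybenzyl ether by DDQ (hydride abstraction from the electron-rich benzylic position, then hydrolysis of the oxocarbenium ion) frees the C7 hydroxyl under neutral conditions that leave the terminal alkene and the stearate intact, the ester being unable to reach the trans-disposed C7 oxygen.

**Compound list**

1 | dimethyl (R)-malate | COC(=O)C[C@@H](O)C(=O)OC | starting material
2 | methyl (3R)-3,4-dihydroxybutanoate | COC(=O)C[C@@H](O)CO | intermediate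
3 | methyl (3R)-4-[(tert-butyldiphenylsilyl)oxy]-3-hydroxybutanoate | COC(=O)C[C@@H](O)CO[Si](c1ccccc1)(c1ccccc1)C(C)(C)C | intermediate
4 | pent-1-en-3-ol (racemic) | C=CC(O)CC | starting material
5 | pent-1-en-3-yl 2,2,2-trichloroacetimidate (racemic) | C=CC(CC)OC(=N)C(Cl)(Cl)Cl | intermediate
6 | methyl (3R)-4-[(tert-butyldiphenylsilyl)oxy]-3-(pent-1-en-3-yloxy)butanoate (both configurations at the pentenyl carbon) | COC(=O)C[C@@H](OC(CC)C=C)CO[Si](c1ccccc1)(c1ccccc1)C(C)(C)C | intermediate
7 | (3R)-4-[(tert-butyldiphenylsilyl)oxy]-3-(pent-1-en-3-yloxy)butanoic acid | OC(=O)C[C@@H](OC(CC)C=C)CO[Si](c1ccccc1)(c1ccccc1)C(C)(C)C | intermediate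
8 | isobutyl carbonic mixed anhydride of 7 | CC(C)COC(=O)OC(=O)C[C@@H](OC(CC)C=C)CO[Si](c1ccccc1)(c1ccccc1)C(C)(C)C | intermediate
9 | (4R)-5-[(tert-butyldiphenylsilyl)oxy]-1-diazo-4-(pent-1-en-3-yloxy)pentan-2-one | [N-]=[N+]=CC(=O)C[C@@H](OC(CC)C=C)CO[Si](c1ccccc1)(c1ccccc1)C(C)(C)C | intermediate
10 | copper carbenoid of 9 (ancillary ligands on copper omitted) | [Cu]=CC(=O)C[C@@H](OC(CC)C=C)CO[Si](c1ccccc1)(c1ccccc1)C(C)(C)C | intermediate
11 | (5R)-5-{[(tert-butyldiphenylsilyl)oxy]methyl}-3-oxo-1-(pent-1-en-3-yl)oxolan-1-ium-2-ide (oxonium ylide) | CCC(C=C)[O+]1[CH-]C(=O)C[C@@H]1CO[Si](c2ccccc2)(c3ccccc3)C(C)(C)C | intermediate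
12 | (2S,5R)-5-{[(tert-butyldiphenylsilyl)oxy]methyl}-2-[(2E)-pent-2-en-1-yl]oxolan-3-one | CC(C)(C)[Si](c1ccccc1)(c1ccccc1)OC[C@H]1CC(=O)[C@H](C/C=C/CC)O1 | intermediate
13 | (2S,3S,5R)-5-{[(tert-butyldiphenylsilyl)oxy]methyl}-2-[(2E)-pent-2-en-1-yl]oxolan-3-ol | CC(C)(C)[Si](c1ccccc1)(c1ccccc1)OC[C@H]1C[C@H](O)[C@H](C/C=C/CC)O1 | intermediate
14 | (2S,3S,5R)-5-{[(tert-butyldiphenylsilyl)oxy]methyl}-2-pentyloxolan-3-ol | CC(C)(C)[Si](c1ccccc1)(c1ccccc1)OC[C@H]1C[C@H](O)[C@H](CCCCC)O1 | intermediate
15 | tert-butyl({(2R,4S,5S)-4-[(4-methoxybenzyl)oxy]-5-pentyloxolan-2-yl}methoxy)diphenylsilane | CC(C)(C)[Si](c1ccccc1)(c1ccccc1)OC[C@H]1C[C@H](OCc2ccc(OC)cc2)[C@H](CCCCC)O1 | intermediate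
16 | {(2R,4S,5S)-4-[(4-methoxybenzyl)oxy]-5-pentyloxolan-2-yl}methanol | OC[C@H]1C[C@H](OCc2ccc(OC)cc2)[C@H](CCCCC)O1 | intermediate
17 | (2R,4S,5S)-4-[(4-methoxybenzyl)oxy]-5-pentyloxolane-2-carbaldehyde | O=C[C@H]1C[C@H](OCc2ccc(OC)cc2)[C@H](CCCCC)O1 | intermediate
18 | 9-bromonon-1-ene | C=CCCCCCCCBr | starting material
19 | non-8-en-1-ylmagnesium bromide | C=CCCCCCCC[Mg]Br | intermediate
20 | (1R)-1-{(2R,4S,5S)-4-[(4-methoxybenzyl)oxy]-5-pentyloxolan-2-yl}dec-9-en-1-ol | C=CCCCCCCC[C@@H](O)[C@H]1C[C@H](OCc2ccc(OC)cc2)[C@H](CCCCC)O1 | intermediate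
21 | stearoyl chloride | CCCCCCCCCCCCCCCCCC(=O)Cl | starting material
22 | (1R)-1-{(2R,4S,5S)-4-[(4-methoxybenzyl)oxy]-5-pentyloxolan-2-yl}dec-9-en-1-yl octadecanoate | C=CCCCCCCC[C@@H](OC(=O)CCCCCCCCCCCCCCCCC)[C@H]1C[C@H](OCc2ccc(OC)cc2)[C@H](CCCCC)O1 | intermediate
23 | (1R)-1-[(2R,4S,5S)-4-hydroxy-5-pentyloxolan-2-yl]dec-9-en-1-yl octadecanoate | C=CCCCCCCC[C@@H](OC(=O)CCCCCCCCCCCCCCCCC)[C@H]1C[C@H](O)[C@H](CCCCC)O1 | target

**Step count and risks**

Total step count: 16. Longest linear sequence: 14 steps (steps 1, 2, 4 to 12, 14 to 16, from 1 to 23); steps 3 and 13 prepare the two coupling partners.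

Steps most likely to fail:

Step 4. The ionised imidate may be captured at the primary allyl terminus (allylic transposition to a linear ether), may rearrange to the allylic amide, or the acid may erode the silyl ether. The fallback replaces the cationic alkylation by a metal-catalysed allylic substitution and sets out from 3 and 4. Alcohol 4 with Boc2O and DMAP in CH2Cl2 should give tert-butyl pent-1-en-3-yl carbonate F1. Alcohol 3 would then be allylated with F1 under [Ir(cod)Cl]2, a phosphoramidite ligand and Et2Zn (0.5 equiv) in THF at rt. This is an iridium-catalysed allylic etherification, in which the zinc-activated oxygen nucleophile attacks the substituted terminus of the allyl–iridium intermediate. It comes back to the route at 6.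

Step 7. With the α-branched migrating group the ylide may divert into a [1,2]-shift, the carbenoid into C–H insertion or dimerisation, or the shift may proceed with insufficient trans selectivity. The fallback uses the unsubstituted allyl ether, the best-established substrate class for this copper-catalysed rearrangement, and supplies the two missing carbons afterwards by olefin cross-metathesis. It sets out from 3. Allyl 2,2,2-trichloroacetimidate with catalytic TfOH should convert 3 into methyl (3R)-3-(allyloxy)-4-[(tert-butyldiphenylsilyl)oxy]butanoate F2. Saponification of F2 with LiOH then gives (3R)-3-(allyloxy)-4-[(tert-butyldiphenylsilyl)oxy]butanoic acid F3. Treatment of F3 with iBuOCOCl and Et3N gives the isobutyl carbonic mixed anhydride F4, and diazomethane converts F4 into (4R)-4-(allyloxy)-5-[(tert-butyldiphenylsilyl)oxy]-1-diazopentan-2-one F5. Cu(acac)2 in THF at reflux should take F5, through the copper carbenoid F6 and the O-allyl oxonium ylide F7, to (2S,5R)-2-allyl-5-{[(tert-butyldiphenylsilyl)oxy]methyl}oxolan-3-one F8. Cross-metathesis of F8 with excess (Z)-hex-3-ene and the second-generation Grubbs catalyst, (H2IMes)(PCy3)Cl2Ru=CHPh, in CH2Cl2 at 40 °C would give 12, where the route is rejoined; the alkene geometry obtained is of no consequence because step 9 saturates it.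

Step 14. Incomplete chelation may let the open-chain (Felkin–Anh) pathway compete and erode facial selectivity at C10, and the α-alkoxy aldehyde may partly epimerise before addition. The fallback sets C10 by hydride delivery to a ketone instead of by C–C bond formation and sets out from 17. Addition of 19 in Et2O at −78 °C without regard to selectivity gives 20 together with (1S)-1-{(2R,4S,5S)-4-[(4-methoxybenzyl)oxy]-5-pentyloxolan-2-yl}dec-9-en-1-ol F9. Dess–Martin oxidation of the mixture of 20 and F9 gives 1-{(2R,4S,5S)-4-[(4-methoxybenzyl)oxy]-5-pentyloxolan-2-yl}dec-9-en-1-one F10. Reduction of F10 with LiBH(sBu)3 in THF at −78 °C, which reduces α-alkoxy ketones under Felkin–Anh control to the threo alcohol, would bring the material back to the route at 20.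

**Further compounds**

F1 | step 4 | tert-butyl pent-1-en-3-yl carbonate | C=CC(CC)OC(=O)OC(C)(C)C
F2 | step 7 | methyl (3R)-3-(allyloxy)-4-[(tert-butyldiphenylsilyl)oxy]butanoate | COC(=O)C[C@@H](OCC=C)CO[Si](c1ccccc1)(c1ccccc1)C(C)(C)C
F3 | step 7 | (3R)-3-(allyloxy)-4-[(tert-butyldiphenylsilyl)oxy]butanoic acid | OC(=O)C[C@@H](OCC=C)CO[Si](c1ccccc1)(c1ccccc1)C(C)(C)C
F4 | step 7 | isobutyl carbonic mixed anhydride of F3 | CC(C)COC(=O)OC(=O)C[C@@H](OCC=C)CO[Si](c1ccccc1)(c1ccccc1)C(C)(C)C
F5 | step 7 | (4R)-4-(allyloxy)-5-[(tert-butyldiphenylsilyl)oxy]-1-diazopentan-2-one | [N-]=[N+]=CC(=O)C[C@@H](OCC=C)CO[Si](c1ccccc1)(c1ccccc1)C(C)(C)C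
F6 | step 7 | copper carbenoid of F5 (ancillary ligands on copper omitted) | [Cu]=CC(=O)C[C@@H](OCC=C)CO[Si](c1ccccc1)(c1ccccc1)C(C)(C)C
F7 | step 7 | O-allyl oxonium ylide, (5R)-1-allyl-5-{[(tert-butyldiphenylsilyl)oxy]methyl}-3-oxooxolan-1-ium-2-ide | C=CC[O+]1[CH-]C(=O)C[C@@H]1CO[Si](c2ccccc2)(c3ccccc3)C(C)(C)C
F8 | step 7 | (2S,5R)-2-allyl-5-{[(tert-butyldiphenylsilyl)oxy]methyl}oxolan-3-one | CC(C)(C)[Si](c1ccccc1)(c1ccccc1)OC[C@H]1CC(=O)[C@H](CC=C)O1
F9 | step 14 | (1S)-1-{(2R,4S,5S)-4-[(4-methoxybenzyl)oxy]-5-pentyloxolan-2-yl}dec-9-en-1-ol | C=CCCCCCCC[C@H](O)[C@H]1C[C@H](OCc2ccc(OC)cc2)[C@H](CCCCC)O1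
F10 | step 14 | 1-{(2R,4S,5S)-4-[(4-methoxybenzyl)oxy]-5-pentyloxolan-2-yl}dec-9-en-1-one | C=CCCCCCCCC(=O)[C@H]1C[C@H](OCc2ccc(OC)cc2)[C@H](CCCCC)O1
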